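## Structural features

The target is a C20 bromoditerpenoid acetate in two halves joined by one methylene (C12). The core is a cyclohexane (C1–C5 and C8) whose C1 and C5 are bridged by a γ-lactone (O6–C7, a 6-oxabicyclo[3.2.1]octan-7-one) and whose C1–C8 bond is shared with a cis-fused cyclopentane (C9–C11); ring A is a 4-bromo-3,3-dimethylcyclohexyl acetate (C1'–C6') attached through C12 at its carbinol carbon C1'. Five of the seven stereocentres lie in the core, four of them contiguous (C2–C1–C8–C9) around the quaternary C1: the C2 bromine is equatorial on the lactone face with its axial hydrogen pointing at C9, the C8 hydrogen is syn to the lactone, and the C9 hydrogen is cis to it, so C12 sits on the concave face under the six-membered ring; C5 carries methyl and the lactone oxygen. In ring A the acetate is axial and cis to the equatorial bromine at C4' (C12 equatorial); these two centres are insulated from the core by C12, so neither half can control the other and both must be made enantiopure. The fragile groups are the two secondary, neopentylic bromides (elimination, hydrogenolysis, single-electron reduction), the tertiary acetate (ionisation, elimination) and the lactone (strong bases and hydrides). The real difficulty is the congested C2–C1–C8–C9 array and the two C–Br bonds next to fully substituted carbons, where substitution is slow. The key step exploits that C1 lies between the lactone carbonyl C7 and C2, a carbon that can be carried as a ketone, so C1 is the α-carbon of a β-keto ester; the methyl carbinol C5 is 1,3 to C1 across C8, exactly where a 6-endo radical closure leaves a tertiary centre within reach of the C7 ester.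

## Logic of the disconnections

**31 to 30.** The acetate C–O bond at C1' is cut first. The tertiary acetate is the group most prone to ionise or eliminate, so it is added last, and 30 tolerates more chemistry than 31. The forward step must acylate a hindered axial tertiary alcohol under non-ionising conditions.

**30 to 24 and 29.** The C12–C1' bond is cut. It is the only bond between the two stereochemically independent halves, and it gives two fragments of similar size. C1' is then created under the control of ring A itself (the axial methyl at C3' directs attack). The forward step must generate a primary organometallic from 24 beside a lactone and two secondary bromides, and must add it equatorially to 29.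

**29 to 25 through 28, 27 and 26.** The C4'–Br bond is traced to a C–O bond of opposite configuration (28), the ring bond C2'–C3' to an epoxide opening by an enol silane (27), and the epoxide to the prenyl alkene (26, 25). An oxygen stereocentre next to the gem-dimethyl carbon is available by asymmetric epoxidation, which a bromine stereocentre is not. The forward steps must open the epoxide 6-endo at its tertiary carbon and substitute with inversion at a neopentylic carbinol.

**24 to 21 through 23 and 22.** The C12–I and O–Si bonds are functional-group changes; then the C9–H and C10–H bonds are cut. A C9 centre whose substituent lies on the concave face is best made by adding hydrogen to the convex face of a cyclopentene. The forward hydrogenation must spare the C2 bromide.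

**21 to 18 through 20 and 19.** The C9=C10 bond is cut by ring-closing metathesis, the methylene of 20 goes back to the ketone of 19, and that ketone to the ketal of 18. The two alkene arms are cis by construction, so only the cis-fused ring can form. The ketal is needed because a ketone conjugated to the alkene would deactivate it in the key step. The forward steps must methylenate a hindered, enolisable ketone without epimerising C8 and hydrolyse the ketal without losing the silyl ether.

**18 to 16 through 17.** The C2–Br bond is traced to an axial C2–OH of opposite configuration (17) and this to the C2 ketone (16). C2 has to be a ketone in the key step, and it must be converted before the side-chain ketone is unmasked, otherwise two ketones would compete in the methylenation. The forward steps need equatorial hydride delivery and then inversion at a neopentylic axial carbinol.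

**16 to 15.** The C1–C8 bond and the C5–O6 bond are cut together. This opens both the cyclohexanone and the lactone, removes three stereocentres and leaves an acyclic 2-allyl β-keto ester. The forward step needs a Z alkene, an axial ester in the chair transition state, a chiral ester for the absolute sense and a ketal that survives the oxidant.

**15 to 9, 10, 11 and 14 through 13 and 12.** The C2–allyl bond of 15 is cut (13 and 14), then the C4–C5 bond of the keto ester chain (12 and 9), then the ester C–O bond (10 and 11). All three are standard acetoacetate bond formations. The γ-alkylation must keep the Z geometry of 9.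

**9 to 1 through 8, 7, 5, 4 and 3.** The C–Br and ester functions are adjusted (8, 7), then the C=C bond is cut by a Z-selective olefination into 5 and 6. 5 is traced through 4 and 3 to 1, whose carbonyl carbon becomes C9 and whose CH2OH groups become C12 and the alkene CH (C8). The olefination must give the Z trisubstituted alkene at a neopentyl-type aldehyde.

## Other disconnections considered

**Alternative 1:** The cut is the C1–C2 bond, with the cyclopentane already present as a cyclopentenone and C2 as a side-chain aldehyde on a chain whose C5 carbinol comes from dehydrolinalool. In the forward step a chiral triazolium carbene turns the aldehyde into an acyl-anion equivalent. It adds to the ester-bearing alkene carbon (future C1) of the enone, closes the cyclohexanone and would give the cis-fused hydrindane dione ester A1.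
- In favour: stereocontrol is catalytic, the tertiary carbinol is taken from a cheap alcohol, and the five-membered ring never has to be built on a finished bicycle. Up to the bicyclic stage this plan is the better one on step count, and a tunable catalyst is better than a stoichiometric auxiliary.
- Against: addition of a Breslow intermediate to a β,β-disubstituted enone carbon to make a quaternary centre is the least reactive kind of Stetter acceptor. The catalyst must override the existing C5 centre, and the ring fusion rests on an enolate protonation. A1 carries two ketones (C2, C9) and an ester of similar reactivity, and the lactone still has to be closed from a hindered ester and a silylated tertiary alcohol.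
- Comparison: in structure, the C9 carbonyl of A1 is a good handle for C12 but leaves the concave C9 configuration to a late hydrogenation, as here. In mechanism, the radical–polar crossover forms the quaternary centre through an early, sterically tolerant transition state and closes the lactone in the same operation, which the two-electron umpolung does not. In step economy, the early gain of A1 is likely spent on telling three carbonyl groups apart. The C2 ketone-to-bromide problem is equal in both.

**Alternative 2:** The cut is the C8–C9 bond. In the forward sense a dearomatised (Birch-alkylated) benzoic acid is iodolactonised, which puts O6 on C5 and iodine on C8. The secondary C8 radical then adds 5-exo to the E alkene of a side chain that already carries ring A, closing the cyclopentane and giving the complete skeleton A2 with a ketone at C2.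
- In favour: it is the most convergent plan; ring A with its acetate and bromide is in place before the key step, the lactone comes from a classical iodolactonisation, and only the C2 ketone remains to be converted. After its key step it is clearly shorter than the chosen plan.
- Against: C9 is set in the radical transition state, which normally puts the new substituent on the convex face, whereas the target needs C12 on the concave face. The chain-carrying hydride would also attack the secondary C4' bromide. The neopentylic C2 bromination falls on the most advanced intermediate, beside a tertiary acetate and a second bromide. Absolute control needs an asymmetric dearomatisation as well as enantiopure ring A, and every later step carries diastereomers if either is imperfect.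
- Comparison: in structure both plans need the same ring A synthon (equal). In mechanism the chosen plan sets C9 by a hydrogenation whose facial bias agrees with the target, where the radical closure likely opposes it. In step economy A2 is better, but its risk is concentrated at the end.

**Alternative 3:** The cuts are the C1–C8 and C2–C3 bonds. In the forward sense a tetraene, whose 2-methyl Z-diene and Z-2-alkyl-3-bromoacrylate are linked by three carbons, undergoes an intramolecular Diels–Alder reaction that closes cyclopentane and cyclohexene together and would give the bromo hexahydroindene ester A3. Acid then protonates the ring alkene and the ester closes the lactone at C5.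
- In favour: the C2–Br bond is made with its configuration fixed by the dienophile geometry, so no substitution at a neopentylic carbon is needed in the core. On this point it is better than the chosen plan. It forms two rings and three stereocentres in one step (equal to step 10), and the exocyclic methylene at C9 is a handle for C12.
- Against: a Z-diene reaches the s-cis conformation with difficulty, the trisubstituted β-bromoacrylate is a hindered dienophile, and the cross-conjugated triene offers a second diene pairing. No reliable source of absolute configuration is evident. The lactonisation must protonate the ring alkene in the presence of the exocyclic one, and heat or acid invite loss of HBr.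
- Comparison: in structure A3 and 16 hold the same three core centres, and A3 already has the bromine. In mechanism the cycloaddition depends on an endo/exo preference that is hard to predict, whereas the chair radical closure has a clear stereochemical model. In step economy the two are about equal once the tetraene synthesis and the C12 chemistry are counted.

Key step: step 10

Assumption: induction by the 8-phenylmenthyl ester follows the aryl-shielding model for α-alkyl acetoacetate radicals (ring-ketone carbon syn to the ester carbonyl); the enantiomer of auxiliary 11 is chosen to deliver the C1 configuration of the target.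

## Route

Step 1
Reactants: 1 1,3-dihydroxyacetone (commercial as its dimer)
Product: 3 (1,3-dioxolane-2,2-diyl)dimethanol, via 2,2-dimethoxypropane-1,3-diol 2 (not isolated)
Conditions: HC(OMe)3, TsOH·H2O (cat.), MeOH, 25 °C; then HOCH2CH2OH, 50 °C, MeOH removed
Reagents that add atoms: ethylene glycol, OCCO
Why: Acid-catalysed ketalisation; the orthoformate gives the dimethyl ketal 2 at room temperature (avoiding acid-promoted dehydration of 1), and ethylene glycol then exchanges in to the more stable cyclic ketal as methanol is removed (transketalisation).

Step 2
Reactants: 3 (1,3-dioxolane-2,2-diyl)dimethanol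
Product: 4 mono-TBDPS ether, {2-[(tert-butyldiphenylsilyloxy)methyl]-1,3-dioxolan-2-yl}methanol
Conditions: NaH (1.0 equiv), THF, 0 °C; then t-BuPh2SiCl
Reagents that add atoms: tert-butyl(chloro)diphenylsilane, CC(C)(C)[Si](Cl)(c1ccccc1)c1ccccc1
Why: Monosilylation of a symmetrical diol through its mono-sodium alkoxide; the acid-stable TBDPS group is chosen because it must survive acetic acid in step 10 and aqueous trifluoroacetic acid in step 13.

Step 3
Reactants: 4 mono-TBDPS ether
Product: 5 2-[(tert-butyldiphenylsilyloxy)methyl]-1,3-dioxolane-2-carbaldehyde
Conditions: Dess–Martin periodinane, CH2Cl2, 0 → 25 °C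
Reagents that add atoms: none
Why: Dess–Martin oxidation of a neopentyl-type primary alcohol; the aldehyde has no α-hydrogen, so it cannot enolise or eliminate, and it is used without storage.

Step 4
Reactants: 5 ketal aldehyde; 6 methyl 2-[bis(2,2,2-trifluoroethoxy)phosphoryl]propanoate
Product: 7 methyl (Z)-3-{2-[(tert-butyldiphenylsilyloxy)methyl]-1,3-dioxolan-2-yl}-2-methylprop-2-enoate
Conditions: KN(SiMe3)2, 18-crown-6, THF, −78 °C
Reagents that add atoms: none
Why: Still–Gennari olefination; the electron-poor phosphonate under dissociating conditions eliminates from the kinetic adduct and should give the Z trisubstituted enoate with ester and ketal carbon cis. This geometry is the source of the C8 configuration in step 10.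

Step 5
Reactants: 7 Z-enoate
Product: 8 (Z)-3-{2-[(tert-butyldiphenylsilyloxy)methyl]-1,3-dioxolan-2-yl}-2-methylprop-2-en-1-ol
Conditions: i-Bu2AlH (2.2 equiv), CH2Cl2, −78 °C
Reagents that add atoms: none
Why: 1,2-Reduction of the enoate by the aluminium hydride at low temperature; the alkene geometry, ketal and silyl ether are untouched.

Step 6
Reactants: 8 Z-allylic alcohol
Product: 9 Z-allylic bromide, tert-butyl({2-[(Z)-3-bromo-2-methylprop-1-enyl]-1,3-dioxolan-2-yl}methoxy)diphenylsilane
Conditions: CBr4, PPh3, 2,6-lutidine, CH2Cl2, −20 → 0 °C
Reagents that add atoms: tetrabromomethane, BrC(Br)(Br)Br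
Why: Appel bromination of a primary allylic alcohol (SN2 at CH2, so no allylic transposition is expected); the buffered neutral medium spares the ketal.

Step 7
Reactants: 10 methyl acetoacetate; 11 8-phenylmenthol (the enantiomer that delivers 16 in step 10)
Product: 12 8-phenylmenthyl 3-oxobutanoate
Conditions: DMAP (cat.), toluene, reflux (MeOH distilled off)
Reagents that add atoms: none
Why: DMAP-catalysed transesterification of a β-keto ester (acyl-ketene pathway), driven by removal of methanol.

Step 8
Reactants: 12 8-phenylmenthyl acetoacetate; 9 Z-allylic bromide
Product: 13 8-phenylmenthyl (Z)-7-{2-[(tert-butyldiphenylsilyloxy)methyl]-1,3-dioxolan-2-yl}-6-methyl-3-oxohept-6-enoate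
Conditions: LiN(i-Pr)2 (2.1 equiv), THF, −78 → 0 °C; then 9, 0 °C
Reagents that add atoms: none
Why: γ-Alkylation of the acetoacetate dianion; the more basic terminal carbanion displaces the primary allylic bromide by SN2, which keeps the Z geometry.

Step 9
Reactants: 13 γ-alkylated keto ester; 14 allyl bromide
Product: 15 8-phenylmenthyl (Z)-2-allyl-7-{2-[(tert-butyldiphenylsilyloxy)methyl]-1,3-dioxolan-2-yl}-6-methyl-3-oxohept-6-enoate (both C2 epimers)
Conditions: NaH (1.0 equiv), THF, 0 °C; then 14, 0 → 25 °C
Reagents that add atoms: none
Why: C-Alkylation of the β-keto ester sodium enolate; one equivalent of base limits dialkylation, and the new C2 centre is irrelevant because it becomes the radical centre.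

Step 10
Reactants: 15 2-allyl β-keto ester
Product: 16 (1S,5S,8S)-1-allyl-8-{2-[(tert-butyldiphenylsilyloxy)methyl]-1,3-dioxolan-2-yl}-5-methyl-6-oxabicyclo[3.2.1]octane-2,7-dione
Conditions: Mn(OAc)3·2H2O (2.2 equiv), Cu(OAc)2·H2O (0.5 equiv), KOAc, AcOH, 25 → 40 °C
Reagents that add atoms: water, O
Why: Mn(OAc)3 converts the β-keto ester into its manganese enolate and oxidises it to the electrophilic α-radical (closest known type: oxidative free-radical cyclisation of unsaturated α-alkyl acetoacetates with trivalent manganese and divalent copper, including 8-phenylmenthyl esters). The radical closes 6-endo-trig on the CH carbon of the Z alkene, forming C1–C8 and the cyclohexanone; 6-endo wins over 5-exo because the ketone lies inside the forming ring and the other alkene carbon is fully substituted, which also leaves a tertiary radical at C5. Cu(OAc)2, turned over by trivalent manganese, oxidises this radical to the cation, and the carbonyl oxygen of the axial ester captures it in a 5-exo closure (C5–O6, γ-lactone); the dialkoxycarbenium ion is hydrolysed by the water of the medium and releases 11. C8 is set by the alkene geometry: in the chair transition state the Z substituent (the ketal arm) is axial and the ester on the radical carbon is axial on the other face, so arm and ester are trans and the later ring fusion can only be cis. C5 is set by the bridge, since the lactone can close only on the face that carries the ester. C1, and with it the absolute configuration of all three centres, is set by the auxiliary, whose phenyl group covers one face of the planar radical. The step needs the ketal to survive until ring closure (an ionised ketal would give an unreactive enone); the α-oxygen, the dioxolane ring and the acetate buffer secure this.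

Step 11
Reactants: 16 keto lactone
Product: 17 hydroxy lactone (C2–OH axial, on the face opposite the lactone bridge, cis to the C8 arm)
Conditions: LiBH(s-Bu)3, THF, −78 °C
Reagents that add atoms: none
Why: Reduction with a bulky borohydride; the axial trajectory at C2 is blocked by the axial C8 substituent (1,3-diaxial), so hydride arrives equatorially from the lactone face and the axial alcohol should form. Lactone and ketal are inert at −78 °C.

Step 12
Reactants: 17 hydroxy lactone
Product: 18 bromo lactone (C2–Br equatorial, on the lactone face, trans to the C8 arm)
Conditions: CBr4, PPh3, 2,6-lutidine, toluene, 25 → 60 °C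
Reagents that add atoms: tetrabromomethane, BrC(Br)(Br)Br
Why: Appel bromination with inversion (SN2) of an axial neopentylic alcohol, a reaction type known for axial carbinols next to a quaternary carbon in bromocyclohexane terpenoid rings. Bromide enters from the lactone face and gives the equatorial bromide, which is also the more stable epimer because an axial bromine would be 1,3-diaxial to C9.

Step 13
Reactants: 18 bromo lactone ketal
Product: 19 bromo lactone ketone (C8 bears a (tert-butyldiphenylsilyloxy)acetyl group)
Conditions: CF3CO2H–H2O (4:1), CH2Cl2, 0 → 25 °C
Reagents that add atoms: water, O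
Why: Acid hydrolysis of the dioxolane; the α-oxygen retards ionisation, hence aqueous trifluoroacetic acid, which the TBDPS ether, the lactone and the equatorial bromide tolerate.

Step 14
Reactants: 19 bromo lactone ketone
Product: 20 diene (C8 bears a 3-(tert-butyldiphenylsilyloxy)prop-1-en-2-yl group, C1 the allyl group)
Conditions: Zn, CH2Br2, TiCl4, THF–CH2Cl2, 0 → 25 °C
Reagents that add atoms: dibromomethane, BrCBr
Why: Takai–Lombardo methylenation; the non-basic zinc–titanium methylene reagent olefinates hindered, enolisable ketones without epimerising the α-centre (C8) and leaves the lactone alone.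

Step 15
Reactants: 20 diene
Product: 21 tricyclic alkene (cyclopentene C9=C10 cis-fused at C1–C8, C9 bears CH2OTBDPS)
Conditions: second-generation Grubbs catalyst (5 mol%), CH2Cl2, 40 °C
Reagents that add atoms: none
Why: Ring-closing metathesis of a 1,6-diene to a trisubstituted cyclopentene; the equatorial allyl on C1 and the axial arm on C8 are on the same side, so only the cis-fused ring can form.

Step 16
Reactants: 21 tricyclic alkene
Product: 22 tricyclic silyl ether (C9–H cis to C8–H, CH2OTBDPS on the concave face)
Conditions: H2 (1 atm), [Ir(cod)(PCy3)(py)]PF6 (5 mol%), CH2Cl2, 25 °C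
Reagents that add atoms: none
Why: Homogeneous hydrogenation of a hindered trisubstituted alkene with a cationic iridium catalyst that tolerates alkyl bromides. Hydrogen is delivered to the convex face (that of C8–H and the lactone carbonyl, which can also bind the metal), so C12 is pushed to the concave side and C9 is set.

Step 17
Reactants: 22 tricyclic silyl ether
Product: 23 primary alcohol (C12–OH)
Conditions: HF·pyridine, pyridine–THF, 0 → 25 °C
Reagents that add atoms: none
Why: Fluoride cleavage of the silyl ether under buffered, weakly acidic conditions, which avoids base-induced loss of HBr.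

Step 18
Reactants: 23 primary alcohol
Product: 24 primary iodide (C12–I)
Conditions: I2, PPh3, imidazole, toluene, 25 → 60 °C
Reagents that add atoms: iodine, II
Why: Appel-type iodination of a primary alcohol (SN2 at CH2); the secondary bromide and the lactone are inert.

Step 19
Reactants: 25 6-methylhept-5-en-2-one
Product: 26 4-[(2S)-3,3-dimethyloxiran-2-yl]butan-2-one
Conditions: L-fructose-derived Shi ketone (0.3 equiv), KHSO5 (Oxone), Bu4NHSO4, MeCN–CH2(OMe)2–aq. buffer pH 10.5, 0 °C
Reagents that add atoms: potassium peroxymonosulfate, [K+].[O-]S(=O)(=O)OO
Why: Shi epoxidation by the chiral dioxirane; the common D-fructose ketone gives (R)-epoxides from R–CH=CMe2 alkenes through the spiro transition state, so its L-series enantiomer is used for the (S)-epoxide. The methyl ketone is a spectator.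

Step 20
Reactants: 26 (S)-epoxy ketone
Product: 27 ({4-[(2S)-3,3-dimethyloxiran-2-yl]but-1-en-2-yl}oxy)trimethylsilane
Conditions: LiN(i-Pr)2, Me3SiCl, THF, −78 °C
Reagents that add atoms: chlorotrimethylsilane, C[Si](C)(C)Cl
Why: Kinetic deprotonation of the methyl ketone at CH3 and O-silylation; the epoxide is inert to the amide base at −78 °C.

Step 21
Reactants: 27 epoxy enol silane
Product: 28 (S)-4-hydroxy-3,3-dimethylcyclohexan-1-one
Conditions: MeAlCl2 (1.2 equiv), CH2Cl2, −78 °C; then 1 M HCl
Reagents that add atoms: none
Why: Lewis-acid-promoted epoxide-initiated cyclisation terminated by an enol silane (6-endo); the activated epoxide opens at its tertiary carbon and the C2'–C3' bond forms. The C–O bond at the secondary carbon is never broken, so the (S) carbinol is retained.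

Step 22
Reactants: 28 (S)-hydroxy ketone
Product: 29 (R)-4-bromo-3,3-dimethylcyclohexan-1-one
Conditions: CBr4, PPh3, CH2Cl2, 0 → 40 °C
Reagents that add atoms: tetrabromomethane, BrC(Br)(Br)Br
Why: Appel bromination with inversion, (S)-alcohol to (R)-bromide; the monocyclic ring can place the leaving group axial for backside attack, as in step 12.

Step 23
Reactants: 24 primary iodide; 29 (R)-bromo ketone
Product: 30 tertiary alcohol (C1'–OH axial, cis to C4'–Br; C12 equatorial)
Conditions: SmI2 (2.5 equiv), NiI2 (2 mol%), THF, 0 °C; aq. NH4Cl
Reagents that add atoms: none
Why: Samarium Barbier reaction, accelerated by NiI2 so that no HMPA is needed and the secondary bromides are left alone; the primary iodide is reduced to the alkylsamarium, which adds to the ketone. Equatorial attack, anti to the axial methyl on C3', should give the axial tertiary alkoxide cis to bromine.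

Step 24
Reactants: 30 tertiary alcohol
Product: 31 target (CNP0133010.1)
Conditions: Ac2O, Sc(OTf)3 (2 mol%), MeCN, −20 °C
Reagents that add atoms: acetic anhydride, CC(=O)OC(C)=O
Why: Sc(OTf)3-catalysed acetylation of a hindered tertiary alcohol at low temperature, conditions under which tertiary alcohols are acylated without elimination.

## Compound list

1 | 1,3-dihydroxyacetone (commercial as its dimer) | OCC(=O)CO | starting material
2 | 2,2-dimethoxypropane-1,3-diol | COC(CO)(CO)OC | intermediate (not isolated)
3 | (1,3-dioxolane-2,2-diyl)dimethanol | OCC1(CO)OCCO1 | intermediate
4 | {2-[(tert-butyldiphenylsilyloxy)methyl]-1,3-dioxolan-2-yl}methanol | OCC1(CO[Si](c2ccccc2)(c2ccccc2)C(C)(C)C)OCCO1 | intermediate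
5 | 2-[(tert-butyldiphenylsilyloxy)methyl]-1,3-dioxolane-2-carbaldehyde | O=CC1(CO[Si](c2ccccc2)(c2ccccc2)C(C)(C)C)OCCO1 | intermediate
6 | methyl 2-[bis(2,2,2-trifluoroethoxy)phosphoryl]propanoate | COC(=O)C(C)P(=O)(OCC(F)(F)F)OCC(F)(F)F | starting material
7 | methyl (Z)-3-{2-[(tert-butyldiphenylsilyloxy)methyl]-1,3-dioxolan-2-yl}-2-methylprop-2-enoate | COC(=O)/C(C)=C\C1(CO[Si](c2ccccc2)(c2ccccc2)C(C)(C)C)OCCO1 | intermediate
8 | (Z)-3-{2-[(tert-butyldiphenylsilyloxy)methyl]-1,3-dioxolan-2-yl}-2-methylprop-2-en-1-ol | OC/C(C)=C\C1(CO[Si](c2ccccc2)(c2ccccc2)C(C)(C)C)OCCO1 | intermediate
9 | tert-butyl({2-[(Z)-3-bromo-2-methylprop-1-enyl]-1,3-dioxolan-2-yl}methoxy)diphenylsilane | BrC/C(C)=C\C1(CO[Si](c2ccccc2)(c2ccccc2)C(C)(C)C)OCCO1 | intermediate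
10 | methyl acetoacetate | COC(=O)CC(C)=O | starting material
11 | 8-phenylmenthol (auxiliary, released again in step 10; one enantiomer, its stereochemistry not shown here or in 12, 13 and 15) | CC1CCC(C(C1)O)C(C)(C)c1ccccc1 | starting material
12 | 8-phenylmenthyl 3-oxobutanoate | CC1CCC(C(C1)OC(=O)CC(C)=O)C(C)(C)c1ccccc1 | intermediate
13 | 8-phenylmenthyl (Z)-7-{2-[(tert-butyldiphenylsilyloxy)methyl]-1,3-dioxolan-2-yl}-6-methyl-3-oxohept-6-enoate | CC1CCC(C(C1)OC(=O)CC(=O)CC/C(C)=C\C1(CO[Si](c2ccccc2)(c2ccccc2)C(C)(C)C)OCCO1)C(C)(C)c1ccccc1 | intermediate
14 | allyl bromide | C=CCBr | starting material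
15 | 8-phenylmenthyl (Z)-2-allyl-7-{2-[(tert-butyldiphenylsilyloxy)methyl]-1,3-dioxolan-2-yl}-6-methyl-3-oxohept-6-enoate (both C2 epimers) | CC1CCC(C(C1)OC(=O)C(CC=C)C(=O)CC/C(C)=C\C1(CO[Si](c2ccccc2)(c2ccccc2)C(C)(C)C)OCCO1)C(C)(C)c1ccccc1 | intermediate
16 | (1S,5S,8S)-1-allyl-8-{2-[(tert-butyldiphenylsilyloxy)methyl]-1,3-dioxolan-2-yl}-5-methyl-6-oxabicyclo[3.2.1]octane-2,7-dione (C8 arm anti to the lactone bridge) | C=CC[C@@]12C(=O)O[C@@](C)(CCC1=O)[C@H]2C1(CO[Si](c2ccccc2)(c2ccccc2)C(C)(C)C)OCCO1 | intermediate
17 | 2-hydroxy analogue of 16: C2–OH axial, opposite the lactone bridge and cis to the C8 arm; C1, C5, C8 as in 16 | C=CC[C@@]12C(=O)O[C@@](C)(CC[C@@H]1O)[C@H]2C1(CO[Si](c2ccccc2)(c2ccccc2)C(C)(C)C)OCCO1 | intermediate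
18 | 2-bromo analogue of 16: C2–Br equatorial, on the lactone face and trans to the C8 arm | C=CC[C@@]12C(=O)O[C@@](C)(CC[C@H]1Br)[C@H]2C1(CO[Si](c2ccccc2)(c2ccccc2)C(C)(C)C)OCCO1 | intermediate
19 | 1-allyl-2-bromo-8-[(tert-butyldiphenylsilyloxy)acetyl]-5-methyl-6-oxabicyclo[3.2.1]octan-7-one, configuration as in 18 | C=CC[C@@]12C(=O)O[C@@](C)(CC[C@H]1Br)[C@H]2C(=O)CO[Si](c1ccccc1)(c1ccccc1)C(C)(C)C | intermediate
20 | 1-allyl-2-bromo-8-[3-(tert-butyldiphenylsilyloxy)prop-1-en-2-yl]-5-methyl-6-oxabicyclo[3.2.1]octan-7-one, configuration as in 18 | C=CC[C@@]12C(=O)O[C@@](C)(CC[C@H]1Br)[C@H]2C(=C)CO[Si](c1ccccc1)(c1ccccc1)C(C)(C)C | intermediate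
21 | tricyclic alkene: bromo lactone core with cyclopentene (C9=C10) cis-fused at C1–C8, CH2OTBDPS on C9 | C(O[Si](c1ccccc1)(c1ccccc1)C(C)(C)C)C2=CC[C@@]34C(=O)O[C@@](C)(CC[C@H]3Br)[C@@H]24 | intermediate
22 | tricyclic silyl ether: saturated core, C9–H cis to C8–H, CH2OTBDPS on the concave face | C(O[Si](c1ccccc1)(c1ccccc1)C(C)(C)C)[C@H]2CC[C@@]34C(=O)O[C@@](C)(CC[C@H]3Br)[C@@H]24 | intermediate
23 | primary alcohol of the tricyclic bromo lactone (C12–OH) | OC[C@H]2CC[C@@]34C(=O)O[C@@](C)(CC[C@H]3Br)[C@@H]24 | intermediate
24 | primary iodide of the tricyclic bromo lactone (C12–I) | IC[C@H]2CC[C@@]34C(=O)O[C@@](C)(CC[C@H]3Br)[C@@H]24 | intermediate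
25 | 6-methylhept-5-en-2-one (sulcatone) | CC(=O)CCC=C(C)C | starting material
26 | 4-[(2S)-3,3-dimethyloxiran-2-yl]butan-2-one | CC(=O)CC[C@@H]1OC1(C)C | intermediate
27 | ({4-[(2S)-3,3-dimethyloxiran-2-yl]but-1-en-2-yl}oxy)trimethylsilane | C=C(O[Si](C)(C)C)CC[C@@H]1OC1(C)C | intermediate
28 | (S)-4-hydroxy-3,3-dimethylcyclohexan-1-one | O=C1CC[C@H](O)C(C)(C)C1 | intermediate
29 | (R)-4-bromo-3,3-dimethylcyclohexan-1-one | O=C1CC[C@@H](Br)C(C)(C)C1 | intermediate
30 | tertiary alcohol: tricyclic bromo lactone joined through C12 to C1' of the 4-bromo-3,3-dimethylcyclohexanol ring, C1'–OH axial and cis to C4'–Br | O[C@@]1(C[C@H]2CC[C@@]34C(=O)O[C@@](C)(CC[C@H]3Br)[C@@H]24)CC[C@@H](Br)C(C)(C)C1 | intermediate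
31 | CNP0133010.1, the acetate of 30 | CC(=O)O[C@@]1(C[C@H]2CC[C@@]34C(=O)O[C@@](C)(CC[C@H]3Br)[C@@H]24)CC[C@@H](Br)C(C)(C)C1 | target

## Step count and least certain steps

Total: 24 steps. Longest linear sequence: 19 steps (steps 1–6, 8–18, 23 and 24). Step 7 (auxiliary ester) and steps 19–22 (ring A) are side branches.

**Step 10 (key step).** Three things may go wrong.
- Incomplete shielding of one radical face by the auxiliary. Because the auxiliary is expelled in the same step, this lowers the enantiomeric purity directly and cannot be corrected by separating diastereomers.
- Ionisation of the allylic ketal before ring closure, which would stop the cyclisation.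
- Proton loss from the tertiary cation, or hydrolytic opening of the carbenium ion, instead of lactone closure with loss of the bulky secondary alkoxy group.

Fallback: the auxiliary is given up and the methyl ester is used, whose lactonium ion is demethylated cleanly by acetate. Setting out from 9 and 10, the dianion of 10 is alkylated with 9 to the methyl keto ester F1, which is allylated with 14 to the methyl 2-allyl keto ester F2. Oxidative cyclisation under the conditions of step 10 gives 16 together with its enantiomer F3, and chromatography on a chiral stationary phase returns to the route at 16.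

**Step 12.** The axial oxyphosphonium group may undergo anti elimination toward C3, or the substitution may stall because the rear side of the neopentylic C2 is flanked by C7.

Fallback: the C2–H bond is made instead of the C2–Br bond. Setting out from 16, (PhO)3P–Br2 and Et3N convert the ketone into the vinyl bromide F4. Ketal hydrolysis as in step 13 gives the bromo dienone F5, and methylenation as in step 14 gives the triene F6. Ring-closing metathesis as in step 15, to which the vinyl bromide is inert, gives the tricyclic diene F7, and desilylation as in step 17 gives the dienol F8. Hydrogenation of F8 with [Ir(cod)(PCy3)(py)]PF6 should saturate the cyclopentene from the convex face. The C12 hydroxyl, now under the six-membered ring, should then guide hydrogen to the lower face of the bromoalkene, placing bromine equatorial. This returns to the route at 23.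

**Step 22.** Elimination or a methyl shift may compete with substitution at the neopentylic carbinol.

Fallback: the bromine is introduced as an electrophile. Setting out from 25, the kinetic enolate is acetylated (LiN(i-Pr)2, then Ac2O) to the enol acetate F9. Bromonium-induced cation–olefin cyclisation with Et2SBr·SbCl5Br in MeNO2 closes the ring onto the enol acetate and gives 29 together with its enantiomer F10. Chromatography on a chiral stationary phase returns to the route at 29.

**Step 23.** The primary C12 radical formed on the way to the alkylsamarium may abstract the axial hydrogen of C2 (a 1,5-shift that the geometry allows), the secondary bromides may be reduced, or 29 may be enolised and close a cyclopropane.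

Fallback: a two-electron metalation replaces the radical one. Setting out from 24, iodine–lithium exchange (t-BuLi, Et2O–pentane, −78 °C) gives the alkyllithium F11. Transmetalation with CeCl3 gives the weakly basic alkylcerium dichloride F12, which adds to 29 and returns to the route at 30.

## Further compounds

F1 | step 10 | methyl (Z)-7-{2-[(tert-butyldiphenylsilyloxy)methyl]-1,3-dioxolan-2-yl}-6-methyl-3-oxohept-6-enoate | COC(=O)CC(=O)CC/C(C)=C\C1(CO[Si](c2ccccc2)(c2ccccc2)C(C)(C)C)OCCO1
F2 | step 10 | methyl (Z)-2-allyl-7-{2-[(tert-butyldiphenylsilyloxy)methyl]-1,3-dioxolan-2-yl}-6-methyl-3-oxohept-6-enoate | COC(=O)C(CC=C)C(=O)CC/C(C)=C\C1(CO[Si](c2ccccc2)(c2ccccc2)C(C)(C)C)OCCO1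
F3 | step 10 | enantiomer of 16 | C=CC[C@]12C(=O)O[C@](C)(CCC1=O)[C@@H]2C1(CO[Si](c2ccccc2)(c2ccccc2)C(C)(C)C)OCCO1
F4 | step 12 | 1-allyl-2-bromo-8-{2-[(tert-butyldiphenylsilyloxy)methyl]-1,3-dioxolan-2-yl}-5-methyl-6-oxabicyclo[3.2.1]oct-2-en-7-one | C=CC[C@@]12C(=O)O[C@@](C)(CC=C1Br)[C@H]2C1(CO[Si](c2ccccc2)(c2ccccc2)C(C)(C)C)OCCO1
F5 | step 12 | 1-allyl-2-bromo-8-[(tert-butyldiphenylsilyloxy)acetyl]-5-methyl-6-oxabicyclo[3.2.1]oct-2-en-7-one | C=CC[C@@]12C(=O)O[C@@](C)(CC=C1Br)[C@H]2C(=O)CO[Si](c1ccccc1)(c1ccccc1)C(C)(C)C
F6 | step 12 | 1-allyl-2-bromo-8-[3-(tert-butyldiphenylsilyloxy)prop-1-en-2-yl]-5-methyl-6-oxabicyclo[3.2.1]oct-2-en-7-one | C=CC[C@@]12C(=O)O[C@@](C)(CC=C1Br)[C@H]2C(=C)CO[Si](c1ccccc1)(c1ccccc1)C(C)(C)C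
F7 | step 12 | tricyclic diene: vinyl bromide at C2=C3, cyclopentene C9=C10, CH2OTBDPS on C9 | C(O[Si](c1ccccc1)(c1ccccc1)C(C)(C)C)C2=CC[C@@]34C(=O)O[C@@](C)(CC=C3Br)[C@@H]24
F8 | step 12 | tricyclic dienol: F7 with free C12–OH | OCC2=CC[C@@]34C(=O)O[C@@](C)(CC=C3Br)[C@@H]24
F9 | step 22 | 6-methylhepta-1,5-dien-2-yl acetate | C=C(OC(C)=O)CCC=C(C)C
F10 | step 22 | (S)-4-bromo-3,3-dimethylcyclohexan-1-one | O=C1CC[C@H](Br)C(C)(C)C1
F11 | step 23 | alkyllithium from 24 (C12–Li) | [Li]C[C@H]2CC[C@@]34C(=O)O[C@@](C)(CC[C@H]3Br)[C@@H]24
F12 | step 23 | alkylcerium dichloride from F11 (C12–CeCl2) | Cl[Ce](Cl)C[C@H]2CC[C@@]34C(=O)O[C@@](C)(CC[C@H]3Br)[C@@H]24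
A1 | alternative 1 | cis-fused hydrindane dione methyl ester with triethylsilyloxy carbinol | O=C1CC[C@@]2(C(=O)OC)C(=O)CC[C@](C)(O[Si](CC)(CC)CC)[C@@H]12
A2 | alternative 2 | complete skeleton with a ketone at C2 | CC(=O)O[C@@]1(C[C@H]2CC[C@@]34C(=O)O[C@@](C)(CCC3=O)[C@@H]24)CC[C@@H](Br)C(C)(C)C1
A3 | alternative 3 | cis-fused bromo hexahydroindene methyl ester with exocyclic methylene | C=C1CC[C@@]2(C(=O)OC)[C@H](Br)CC=C(C)[C@@H]12
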